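**Plan**

Primed locants number the naphthalene with the chromanyl group on C1' and the methoxy groups on C4' and C5'; ring B is C5'–C8'.
Retrosynthetic cuts, in order: the O5 protecting group and the C5' O-methyl group; the C5'–C4a' bond of ring B; the C8'–C8a' bond (Heck); the C4–C1' bond (cation arylation); the pyranone ring (Claisen condensation, cyclodehydration).
Enabling feature: ring B carries nothing but the C5' oxygen, peri to the C4' methoxy group, so C5' can arrive as a ketene carbon and bond to C4a', the only free ortho carbon of a 5-methoxyphenyl ring whose other ortho carbon (C1') holds the chromanyl group.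
Forward: the pyranone ring is built on 2,6-dihydroxyacetophenone and reduced to the chromanol; the anisole ring is attached at C4, the four-carbon acid chain at its ortho carbon, and ring B closes last, followed by O-methylation and unmasking of O5.
Stereochemistry: C2 (R) comes from a ligand-controlled copper hydride conjugate reduction of the chromone; C4 (S) comes from C2, the arene adding to the chroman-4-yl cation trans to the 2-methyl group.

Key step: step 7

Assumption: (S)-DTBM-SEGPHOS is taken as the ligand enantiomer whose copper hydride gives the (2R) ketone; if the first run shows the opposite sense, its mirror image is used and nothing else changes.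
Remark: the O5 group is a tosylate, not a benzyl ether. It makes the chroman arene a poorer nucleophile than the arene partner in step 5, is inert to strong acid, palladium, hot Ac2O and carbonate, and is removed by hydroxide.
Remark: in the aryl bromide of step 5 the C4 descriptor reads R although the spatial arrangement is that of the target, because bromine raises the CIP rank of the aryl group above C4a.

**Route**

Step 1
Reactants: 1 2,6-dihydroxyacetophenone; 2 ethyl acetate
Product: 4 5-hydroxy-2-methyl-4H-chromen-4-one, via 1,3-diketone 3 (not isolated)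
Conditions: NaH (5 equiv), EtOAc (excess), THF, reflux; then HCl, AcOH, 80 °C
Reagents that add atoms: none
Why: Claisen condensation of the ketone enolate with ethyl acetate gives the 1,3-diketone, and acid closes the pyranone by cyclodehydration, the classical route to 2-methylchromones.

Step 2
Reactants: 4 5-hydroxy-2-methyl-4H-chromen-4-one
Product: 5 2-methyl-4-oxo-4H-chromen-5-yl 4-methylbenzenesulfonate
Conditions: TsCl, K2CO3, acetone, reflux
Reagents that add atoms: 4-methylbenzenesulfonyl chloride (TsCl), Cc1ccc(S(=O)(=O)Cl)cc1
Why: O-sulfonylation of the hydrogen-bonded peri phenol under carbonate, placed here so that no base meets the C2 stereocentre once it exists.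

Step 3
Reactants: 5 2-methyl-4-oxo-4H-chromen-5-yl 4-methylbenzenesulfonate
Product: 6 (2R)-2-methyl-4-oxochroman-5-yl 4-methylbenzenesulfonate
Conditions: Cu(OAc)2·H2O (3 mol %), (S)-DTBM-SEGPHOS (3.3 mol %), (EtO)2MeSiH, t-BuOH, toluene, 0 °C to rt
Reagents that add atoms: none
Why: Copper hydride-catalysed asymmetric conjugate reduction (1,4-hydrosilylation) of a chromone, a known entry to 2-substituted chromanones, in which the ligand-bound copper hydride delivers hydride to one face of C2 (ligand control sets C2 as R) and t-BuOH protonates the copper enolate; any over-reduced alcohol is the product of step 4 anyway.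

Step 4
Reactants: 6 (2R)-2-methyl-4-oxochroman-5-yl 4-methylbenzenesulfonate
Product: 7 (2R,4S)-4-hydroxy-2-methylchroman-5-yl 4-methylbenzenesulfonate (2,4-cis)
Conditions: NaBH4, MeOH, 0 °C
Reagents that add atoms: none
Why: Borohydride reduction of the aryl ketone should give mainly the 2,4-cis alcohol by pseudo-axial hydride attack (substrate control); the C4 configuration is immaterial because C4 is ionised in step 5, so a minor trans epimer is carried along.

Step 5
Reactants: 7 (2R,4S)-4-hydroxy-2-methylchroman-5-yl 4-methylbenzenesulfonate; 8 3-bromoanisole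
Product: 10 (2R,4R)-4-(2-bromo-4-methoxyphenyl)-2-methylchroman-5-yl 4-methylbenzenesulfonate (2,4-trans), via chroman-4-ylium ion 9 (not isolated)
Conditions: 8 (10 equiv), TfOH (10 mol %), (CF3)2CHOH, 0 °C to rt, slow addition of 7
Reagents that add atoms: none
Why: Acid-catalysed dehydrative Friedel–Crafts alkylation through the benzylic cation, in which the arene should react para to its methoxy group and approach the half-chair cation (2-methyl pseudo-equatorial) along the pseudo-axial trajectory, a preference reinforced by the peri 5-tosyloxy group that disfavours a pseudo-equatorial aryl group, so that C4 is set trans to the methyl group under control of C2.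

Step 6
Reactants: 10 (2R,4R)-4-(2-bromo-4-methoxyphenyl)-2-methylchroman-5-yl 4-methylbenzenesulfonate; 11 but-3-enoic acid
Product: 12 (E)-4-{5-methoxy-2-[(2R,4S)-2-methyl-5-(tosyloxy)chroman-4-yl]phenyl}but-3-enoic acid
Conditions: Pd(OAc)2 (5 mol %), P(o-tol)3 (15 mol %), Et3N, MeCN, 100 °C (sealed tube); aq. HCl work-up
Reagents that add atoms: none
Why: Mizoroki–Heck reaction in which the aryl bromide adds oxidatively to zerovalent palladium, the aryl group goes to the terminal alkene carbon and β-hydride elimination toward the benzylic side gives the conjugated (E)-styrenyl acid, the aryl sulfonate being inert to this catalyst and any positional alkene isomer converging in step 7.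

Step 7
Reactants: 12 (E)-4-{5-methoxy-2-[(2R,4S)-2-methyl-5-(tosyloxy)chroman-4-yl]phenyl}but-3-enoic acid
Product: 17 8-methoxy-5-[(2R,4S)-2-methyl-5-(tosyloxy)chroman-4-yl]naphthalen-1-yl acetate, via mixed anhydride 13 (not isolated), via dienylketene 14 (not isolated), via 8aH-naphthalen-1-one 15 (not isolated), via naphthol 16 (not isolated)
Conditions: Ac2O, NaOAc, reflux (about 140 °C)
Reagents that add atoms: acetic anhydride, CC(=O)OC(C)=O
Why: Ac2O converts the acid into the mixed anhydride 13, whose α-protons are removed reversibly by acetate so that the alkene geometry equilibrates through the dienolate, and loss of acetate from that dienolate gives the (Z)-dienylketene 14. Its ketene C=C, styrenyl C=C and one arene C=C form a hexatriene that undergoes thermal disrotatory 6π-electrocyclisation, making the C5'–C4a' bond and closing ring B as the six-membered carbocycle 15. A proton shift restores aromaticity to give naphthol 16, which Ac2O acetylates in the flask. The closest known reaction is the Ac2O/NaOAc cyclisation of 4-arylbut-3-enoic acids and Stobbe half-esters to 1-naphthyl acetates, including closures next to a methoxy group when the para position is blocked. No stereocentre is formed, and neither C2 nor C4 bears a proton that acetate could remove. The step needs site selectivity only, and the substrate secures it because the other ortho carbon (C1') holds the chromanyl group, leaving C4a' next to the methoxy group as the sole point of closure and placing the new oxygen peri to the C4' methoxy group.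

Step 8
Reactants: 17 8-methoxy-5-[(2R,4S)-2-methyl-5-(tosyloxy)chroman-4-yl]naphthalen-1-yl acetate
Product: 16 (2R,4S)-4-(5-hydroxy-4-methoxynaphthalen-1-yl)-2-methylchroman-5-yl 4-methylbenzenesulfonate
Conditions: K2CO3 (0.2 equiv), MeOH, 0 °C to rt
Reagents that add atoms: none
Why: Base-catalysed transesterification (methanolysis) of the aryl acetate returns the naphthol already met as the unisolated intermediate of step 7, the aryl sulfonate being inert to catalytic carbonate at room temperature.

Step 9
Reactants: 16 (2R,4S)-4-(5-hydroxy-4-methoxynaphthalen-1-yl)-2-methylchroman-5-yl 4-methylbenzenesulfonate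
Product: 18 (2R,4S)-4-(4,5-dimethoxynaphthalen-1-yl)-2-methylchroman-5-yl 4-methylbenzenesulfonate
Conditions: MeI, K2CO3, DMF, rt
Reagents that add atoms: iodomethane (MeI), CI
Why: Williamson O-methylation of the naphthoxide, with the sulfonate masking the chroman phenol so that only the C5' oxygen is alkylated.

Step 10
Reactants: 18 (2R,4S)-4-(4,5-dimethoxynaphthalen-1-yl)-2-methylchroman-5-yl 4-methylbenzenesulfonate
Product: 19 (2R,4S)-4-(4,5-dimethoxynaphthalen-1-yl)-2-methylchroman-5-ol (cladonaphchrom A)
Conditions: KOH, MeOH/H2O, reflux; then aq. HCl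
Reagents that add atoms: none
Why: Alkaline hydrolysis of the aryl sulfonate by hydroxide attack at sulfur (S–O cleavage) frees the C5 phenol without touching the methyl ethers, the pyran ring or either stereocentre.

**Compound list**

1 | 2,6-dihydroxyacetophenone | CC(=O)c1c(O)cccc1O | starting material
2 | ethyl acetate | CCOC(C)=O | starting material
3 | 1-(2,6-dihydroxyphenyl)butane-1,3-dione (not isolated, step 1) | CC(=O)CC(=O)c1c(O)cccc1O | intermediate
4 | 5-hydroxy-2-methyl-4H-chromen-4-one | Cc1cc(=O)c2c(O)cccc2o1 | intermediate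
5 | 2-methyl-4-oxo-4H-chromen-5-yl 4-methylbenzenesulfonate | Cc1cc(=O)c2c(OS(=O)(=O)c3ccc(C)cc3)cccc2o1 | intermediate
6 | (2R)-2-methyl-4-oxochroman-5-yl 4-methylbenzenesulfonate | C[C@@H]1CC(=O)c2c(OS(=O)(=O)c3ccc(C)cc3)cccc2O1 | intermediate
7 | (2R,4S)-4-hydroxy-2-methylchroman-5-yl 4-methylbenzenesulfonate (2,4-cis) | C[C@@H]1C[C@H](O)c2c(OS(=O)(=O)c3ccc(C)cc3)cccc2O1 | intermediate
8 | 3-bromoanisole | COc1cccc(Br)c1 | starting material
9 | (2R)-2-methyl-5-(tosyloxy)chroman-4-ylium ion (not isolated, step 5) | C[C@@H]1C[CH+]c2c(OS(=O)(=O)c3ccc(C)cc3)cccc2O1 | intermediate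
10 | (2R,4R)-4-(2-bromo-4-methoxyphenyl)-2-methylchroman-5-yl 4-methylbenzenesulfonate (2,4-trans) | COc1ccc([C@@H]2C[C@@H](C)Oc3cccc(OS(=O)(=O)c4ccc(C)cc4)c32)c(Br)c1 | intermediate
11 | but-3-enoic acid | C=CCC(=O)O | starting material
12 | (E)-4-{5-methoxy-2-[(2R,4S)-2-methyl-5-(tosyloxy)chroman-4-yl]phenyl}but-3-enoic acid | COc1ccc([C@@H]2C[C@@H](C)Oc3cccc(OS(=O)(=O)c4ccc(C)cc4)c32)c(/C=C/CC(=O)O)c1 | intermediate
13 | acetic (E)-4-{5-methoxy-2-[(2R,4S)-2-methyl-5-(tosyloxy)chroman-4-yl]phenyl}but-3-enoic anhydride (not isolated, step 7) | COc1ccc([C@@H]2C[C@@H](C)Oc3cccc(OS(=O)(=O)c4ccc(C)cc4)c32)c(/C=C/CC(=O)OC(C)=O)c1 | intermediate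
14 | (Z)-4-{5-methoxy-2-[(2R,4S)-2-methyl-5-(tosyloxy)chroman-4-yl]phenyl}buta-1,3-dien-1-one (dienylketene, not isolated, step 7) | COc1ccc([C@@H]2C[C@@H](C)Oc3cccc(OS(=O)(=O)c4ccc(C)cc4)c32)c(/C=C\C=C=O)c1 | intermediate
15 | 8-methoxy-5-[(2R,4S)-2-methyl-5-(tosyloxy)chroman-4-yl]naphthalen-1(8aH)-one (either C8a epimer, not isolated, step 7) | COC1=CC=C([C@@H]2C[C@@H](C)Oc3cccc(OS(=O)(=O)c4ccc(C)cc4)c32)C2=CC=CC(=O)C12 | intermediate
16 | (2R,4S)-4-(5-hydroxy-4-methoxynaphthalen-1-yl)-2-methylchroman-5-yl 4-methylbenzenesulfonate (formed in the flask in step 7, isolated in step 8) | COc1ccc([C@@H]2C[C@@H](C)Oc3cccc(OS(=O)(=O)c4ccc(C)cc4)c32)c2cccc(O)c12 | intermediate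
17 | 8-methoxy-5-[(2R,4S)-2-methyl-5-(tosyloxy)chroman-4-yl]naphthalen-1-yl acetate | COc1ccc([C@@H]2C[C@@H](C)Oc3cccc(OS(=O)(=O)c4ccc(C)cc4)c32)c2cccc(OC(C)=O)c12 | intermediate
18 | (2R,4S)-4-(4,5-dimethoxynaphthalen-1-yl)-2-methylchroman-5-yl 4-methylbenzenesulfonate | COc1ccc([C@@H]2C[C@@H](C)Oc3cccc(OS(=O)(=O)c4ccc(C)cc4)c32)c2cccc(OC)c12 | intermediate
19 | (2R,4S)-4-(4,5-dimethoxynaphthalen-1-yl)-2-methylchroman-5-ol (cladonaphchrom A) | COc1cccc2c([C@@H]3C[C@@H](C)Oc4cccc(O)c43)ccc(OC)c12 | target

**Count and risks**

Total step count: 10. Longest linear sequence: 10 steps (from 1).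

Steps most likely to fail:

1. Step 5. The bromoarene is a weak nucleophile, so the cation may instead alkylate a chroman arene, or lose a proton to the 2H-chromene, which then dimerises; attack ortho to the methoxy group may also compete. Fallback, setting out from 7 and returning at 12: the cation is trapped with 3-methoxybenzyl acetate, whose position para to the methoxy group is flanked by a CH2OAc group and is more electron-rich, under the same acid catalysis. This should give {5-methoxy-2-[(2R,4S)-2-methyl-5-(tosyloxy)chroman-4-yl]phenyl}methyl acetate F1. Methanolysis with catalytic K2CO3 would give (2R,4S)-4-[2-(hydroxymethyl)-4-methoxyphenyl]-2-methylchroman-5-yl 4-methylbenzenesulfonate F2, and MnO2 oxidation would give (2R,4S)-4-(2-formyl-4-methoxyphenyl)-2-methylchroman-5-yl 4-methylbenzenesulfonate F3. A Wittig reaction of F3 with (2-carboxyethyl)triphenylphosphonium bromide and NaN(SiMe3)2 would then give acid 12 as an E/Z mixture, acceptable because the geometry equilibrates in step 7. The Heck step is then not needed.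

2. Step 6. Oxidative addition at the hindered, electron-rich aryl bromide may be slow, letting protodebromination and double-bond migration or decarboxylation of the butenoic acid take over. Fallback, setting out from 10 and returning at 12: Suzuki–Miyaura coupling with potassium vinyltrifluoroborate (PdCl2(dppf), Cs2CO3, THF/H2O) would give (2R,4S)-4-(2-ethenyl-4-methoxyphenyl)-2-methylchroman-5-yl 4-methylbenzenesulfonate F4. Olefin cross-metathesis of F4 with but-3-enoic acid 11 (second-generation Hoveyda–Grubbs catalyst, CH2Cl2, 40 °C) would then give 12.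

3. Step 3. Facial discrimination in hydride delivery to the peri-substituted chromone may be insufficient, or the copper enolate may ring-open by β-elimination of the phenoxide and erode the C2 configuration. Fallback, setting out from 5 and returning at 7: hydrogenation over Pd/C would give racemic 2-methyl-4-oxochroman-5-yl 4-methylbenzenesulfonate F5, and NaBH4 would give racemic cis-4-hydroxy-2-methylchroman-5-yl 4-methylbenzenesulfonate F6. Kinetic resolution of F6 with Candida antarctica lipase B and vinyl acetate is expected to acetylate the (4R)-configured enantiomer, in line with the usual lipase preference for (R)-aryl carbinols. That would remove it as (2S,4R)-2-methyl-5-(tosyloxy)chroman-4-yl acetate F7 and leave the (2R,4S) alcohol 7.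

Further compounds
F1 | step 5 | {5-methoxy-2-[(2R,4S)-2-methyl-5-(tosyloxy)chroman-4-yl]phenyl}methyl acetate | COc1ccc([C@@H]2C[C@@H](C)Oc3cccc(OS(=O)(=O)c4ccc(C)cc4)c32)c(COC(C)=O)c1
F2 | step 5 | (2R,4S)-4-[2-(hydroxymethyl)-4-methoxyphenyl]-2-methylchroman-5-yl 4-methylbenzenesulfonate | COc1ccc([C@@H]2C[C@@H](C)Oc3cccc(OS(=O)(=O)c4ccc(C)cc4)c32)c(CO)c1
F3 | step 5 | (2R,4S)-4-(2-formyl-4-methoxyphenyl)-2-methylchroman-5-yl 4-methylbenzenesulfonate | COc1ccc([C@@H]2C[C@@H](C)Oc3cccc(OS(=O)(=O)c4ccc(C)cc4)c32)c(C=O)c1
F4 | step 6 | (2R,4S)-4-(2-ethenyl-4-methoxyphenyl)-2-methylchroman-5-yl 4-methylbenzenesulfonate | COc1ccc([C@@H]2C[C@@H](C)Oc3cccc(OS(=O)(=O)c4ccc(C)cc4)c32)c(C=C)c1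
F5 | step 3 | racemic 2-methyl-4-oxochroman-5-yl 4-methylbenzenesulfonate | CC1CC(=O)c2c(OS(=O)(=O)c3ccc(C)cc3)cccc2O1
F6 | step 3 | racemic cis-4-hydroxy-2-methylchroman-5-yl 4-methylbenzenesulfonate | C[C@@H]1C[C@H](O)c2c(OS(=O)(=O)c3ccc(C)cc3)cccc2O1.C[C@H]1C[C@@H](O)c2c(OS(=O)(=O)c3ccc(C)cc3)cccc2O1
F7 | step 3 | (2S,4R)-2-methyl-5-(tosyloxy)chroman-4-yl acetate | C[C@H]1C[C@@H](OC(C)=O)c2c(OS(=O)(=O)c3ccc(C)cc3)cccc2O1
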